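**Remark on the chemistry (one assumption).** The enolate alkylation of step 7 is taken to go anti to the C7 oxygen (axial attack, opposite the pseudo-axial C6 methyl). The chain and the C7 oxygen must be cis in the key-step precursor, so the C7 centre is reset in steps 8–11.

## Analysis of the target

Compound 27 is a 2,5,5a,6,7,8,9,9a-octahydro-1-benzoxepine. A cyclohexane (ring A: C5a, C6, C7, C8, C9, C9a) is fused through C5a–C9a to a seven-membered oxepene (ring B: O1, C2, C3=C4, C5, C5a, C9a). These locants are used for all intermediates, monocyclic ones included.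

There are four stereocentres. C2 (R) is the allylic ether carbon carrying CH2Br. C5a (R) is the ring-fusion methine. C7 (S) is a secondary bromide next to the C6 gem-dimethyl group. C9a (S) is a fully substituted ether carbon carrying CH3.

H5a, the C9a methyl and the C7 bromine lie on one face of ring A, so the rings are cis-fused (C5 and O1 cis). The CH2Br group at C2 is cis to the C9a methyl across O1. The C3=C4 alkene is trisubstituted and Z.

Sensitive points are the neopentyl-type secondary bromide (elimination, 1,2-methyl shift), the allylic C2–O1 bond (ionisation), the β-bromo ether and the tertiary C9a–O bond. The difficulties are the tetrasubstituted C9a centre between C5a and the quaternary C6, the closure of a seven-membered ether onto it, the remote centre C2, and a C–Br bond at a carbon that resists substitution.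

The strategy rests on C9a. It bears O1 and a methyl group, the pattern left when a methyl nucleophile adds to a cyclic oxocarbenium ion C9a=O1+. The O1–C9a bond, the C9a–CH3 bond and ring B can therefore arise in one operation from a C9a ketone and a C2 hydroxyl.

## Retrosynthetic reasoning

**27 ⇒ 25 (through 26), then 24.** The two C–Br bonds are cut first. Neither bromide would survive the organometallic, Lewis-acidic or basic steps, and both can come from alcohols by phosphonium activation. Substitution at C7 inverts, so the alcohol must be (7R): equatorial and cis to C5. Diol 25 is the desilylated form of 24; silyl ethers pass the organochromium and organoaluminium steps.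

**24 ⇒ 21 (key disconnection).** O1–C9a and C9a–CH3 are cut together. This opens ring B and leaves the C9a ketone and the C2 hydroxyl of the (Z)-alkenyl keto alcohol 21. Cutting here, not at C2–O1, keeps C2 out of the bond-forming event: its oxygen is the nucleophile, so its configuration is carried through. The hardest centre, C9a, becomes the trigonal carbon of oxocarbenium ion 23. The forward reaction must close a seven-membered ring onto a hindered ketone and deliver methyl to the face of C9a cis to H5a. For this, the C7 silyloxy group of 21 must be equatorial together with C5. That fixes the chair of ring A and puts the axial C6 methyl over the other face.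

**21 ⇒ 19 + 20.** The C2–C3 bond is cut next to the carbinol, giving (Z)-alkenyl iodide 19 and aldehyde 20. An alkenylchromium addition tolerates the ketone of 19, keeps the alkene geometry and lets a chiral ligand set C2 independently of ring A.

**19 ⇒ 14 (through 18, 16 and 15).** In 19 the C5 chain and the C7 oxygen are cis, but an enolate alkylation at C5a enters anti to a C7 oxygen. The cis relation is therefore reached by a relay. The C7 carbinol of the trans compound 14 is oxidised (16, with C9a masked as in 15), and the ketone is reduced from its open axial face (18). The temporary (7S) centre controls C5a and is then replaced by the (7R) centre that C5a controls in turn.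

**14 ⇒ 6 + 10.** C5a–C5 and one C6–CH3 bond are cut. Conjugate methyl addition to enone 6 makes the gem-dimethyl group and the C9a/C5a enolate (11, 12) at the position where a ketone enolate would not otherwise form. Allylic bromide 10 brings in C5–C3 with the Z iodide in place.

**10 ⇒ 7.** The Z iodoalkene comes from hydroxyl-directed trans-hydrometalation of alkynol 7 and iodination (9), then exchange of OH for Br.

**6 ⇒ 1.** The carbinol centre of 6 (through 5) is traced to epoxide 3 of the deconjugated ketal 2, made from enone 1. An asymmetric epoxidation sets the absolute configuration of the whole route.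

## Alternatives that were turned down

**Alternative 1:** Ring A is closed by a radical C6–C7 bond formation on a carbocyclic precursor, and O1 is inserted afterwards.
- Forward key step: hydrogen-atom transfer from Fe(acac)3/PhSiH3 to an isopropenyl group on C5a gives the tertiary C6 radical. It adds 6-exo to an aldehyde tethered to C9a and forms the cis-fused hydroxy octalenone A1, with the gem-dimethyl group and the C7 carbinol made in one step.
- For: C5a comes from the chiral pool, and the radical step builds the most congested C–C bond of ring A under mild conditions. On starting-material cost and on the construction of C6 it is stronger than the chosen route.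
- Against: A1 is still two skeletal operations from ring B. A regioselective oxygen insertion is needed next to the quaternary C9a in the presence of the trisubstituted alkene (Baeyer–Villiger type). The resulting lactone carbonyl must then be turned into the C2 stereocentre with its CH2Br carbon, so C2 is made last and under substrate control. The C7 configuration depends on a reversible alkoxy-radical addition, and C9a must be set by two successive enolate alkylations.
- Comparison: the chosen strategy forms O1–C9a directly, sets C2 by reagent control before ring closure, and needs no skeletal change after the key step.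

**Alternative 2:** Ring B is cut at the sp2–sp3 bond C4–C5, and C2 is carried as a lactone carbonyl.
- Forward key step: 9-BBN adds to an exocyclic methylene group on C5a (hydrogen to C5a, boron to C5). Pd(dppf)Cl2/Cs2CO3 then couples the C5 borane with a (Z)-3-iodo-2-methylacryloyl group on the C9a oxygen, closing the unsaturated seven-membered lactone A2.
- For: B-alkyl Suzuki–Miyaura ring closure is established chemistry, so on precedent this step is stronger than the key step chosen here. The Z alkene comes in ready-made.
- Against: C5a would be set by hydroboration of a 1,1-disubstituted alkene between two fully substituted carbons (C6 and C9a). Acylation of the tertiary C9a alcohol is difficult. A2 still lacks the CH2Br carbon, so C2 must be built from the lactone carbonyl by one-carbon addition and reduction. That sets C2 late, through the same kind of oxocarbenium ion at the other end of O1.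
- Comparison: the chosen route pays for a less precedented key step with a two-step endgame from 24 and a C2 centre fixed beforehand.

**Alternative 3:** Ring B is cut at C2–C3.
- Forward key step: SnCl4 ionises a 2-bromo-1-ethoxyethyl group on the C9a oxygen. The oxocarbenium carbon C2 is attacked by the silicon-bearing carbon C3 of a (Z)-vinylsilane, closing the oxepene with loss of silicon and giving A3 with CH2Br in place.
- For: vinylsilane-terminated oxocarbenium cyclisations to oxepenes are well precedented. Silicon fixes the alkene position, and the primary bromide needs no separate step. On precedent and on the handling of the CH2Br carbon it is at least as strong as the chosen plan.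
- Against: C2 is created in the cyclisation and must come out cis to the C9a methyl across O1, under substrate control from a fully substituted C9a. The acetal sits on a tertiary oxygen, so the Lewis acid can also break the C9a–O bond. The C9a carbinol and the vinylsilane must be made first, and the C7 bromide still needs the same hindered substitution.
- Comparison: the chosen strategy fixes C2 by reagent control, makes C9a and ring B together, and uses the C6 methyl as the control element.

Key step: step 13

## Route

Step 1
Reactants: 1 3-methylcyclohex-2-en-1-one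
Product: 2 7-methyl-1,4-dioxaspiro[4.5]dec-7-ene
Conditions: ethylene glycol, p-TsOH (cat.), benzene, reflux, Dean–Stark
Reagents that add atoms: ethylene glycol, OCCO
Why: Acid-catalysed ketalisation of a β-alkyl enone runs through the dienol ether and should give mainly the β,γ-unsaturated ketal (deconjugative ketalisation), which moves the alkene to where an epoxide puts oxygen on the future carbinol carbon.

Step 2
Reactants: 2 7-methyl-1,4-dioxaspiro[4.5]dec-7-ene
Product: 3 (1R,6S)-1-methylspiro[7-oxabicyclo[4.1.0]heptane-3,2'-[1,3]dioxolane]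
Conditions: ent-Shi ketone (enantiomer of the D-fructose-derived catalyst, 30 mol %), KHSO5 (as Oxone), K2CO3, Bu4NHSO4, MeCN–CH2(OMe)2–aq. buffer (pH 10.5), 0 °C
Reagents that add atoms: potassium peroxymonosulfate, [K+].[O-]S(=O)(=O)OO
Why: Shi epoxidation of a trisubstituted cyclic alkene; the chiral dioxirane should transfer oxygen through the spiro transition state, and this catalyst enantiomer is the one that makes the CH epoxide carbon (S).

Step 3
Reactants: 3 (1R,6S)-1-methylspiro[7-oxabicyclo[4.1.0]heptane-3,2'-[1,3]dioxolane]
Product: 5 (S)-4-hydroxy-3-methylcyclohex-2-en-1-one, via epoxy ketone 4 (not isolated)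
Conditions: 1 M HCl, THF, 0 °C → rt
Reagents that add atoms: water, O
Why: Ketal hydrolysis unveils the β,γ-epoxy ketone, which opens by β-elimination through its enol to the γ-hydroxy enone; the C–O bond at the secondary epoxide carbon is not broken, so its configuration becomes that of the carbinol.

Step 4
Reactants: 5 (S)-4-hydroxy-3-methylcyclohex-2-en-1-one
Product: 6 (S)-3-methyl-4-(triethylsilyloxy)cyclohex-2-en-1-one
Conditions: TESCl, imidazole, CH2Cl2, 0 °C
Reagents that add atoms: chlorotriethylsilane, CC[Si](Cl)(CC)CC
Why: Standard silylation; the triethylsilyl ether survives the cuprate and enolate chemistry but is cleaved by dilute acid when the carbinol has done its work.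

Step 5
Reactants: 7 but-2-yn-1-ol
Product: 9 (Z)-3-iodobut-2-en-1-ol, via cyclic vinylalanate 8 (not isolated)
Conditions: NaAlH2(OCH2CH2OCH3)2 (Red-Al), Et2O, 0 °C → rt; then EtOAc; then I2, THF, −78 → 0 °C
Reagents that add atoms: iodine, II
Why: Hydroxyl-directed trans-hydroalumination delivers hydride to C2 and aluminium to C3 within a five-membered alanate; iodinolysis keeps the geometry and puts iodine cis to CH2OH (Z).

Step 6
Reactants: 9 (Z)-3-iodobut-2-en-1-ol
Product: 10 (Z)-1-bromo-3-iodobut-2-ene
Conditions: CBr4, PPh3, CH2Cl2, 0 °C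
Reagents that add atoms: carbon tetrabromide, BrC(Br)(Br)Br
Why: Appel bromination of a primary allylic alcohol under neutral conditions; the vinyl iodide and the alkene geometry are not touched.

Step 7
Reactants: 6 (S)-3-methyl-4-(triethylsilyloxy)cyclohex-2-en-1-one; 10 (Z)-1-bromo-3-iodobut-2-ene
Product: 14 (2R,4S)-4-hydroxy-2-[(2Z)-3-iodobut-2-en-1-yl]-3,3-dimethylcyclohexan-1-one, via trimethylsilyl enol ether 11 (not isolated), via lithium enolate 12 (not isolated), via triethylsilyl ether ketone 13 (not isolated)
Conditions: Me2CuLi, TMSCl, Et2O, −78 → 0 °C; then MeLi, THF, 0 °C; then 10, HMPA, −78 → −20 °C; then 1 M HCl, THF, 0 °C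
Reagents that add atoms: lithium dimethylcuprate, [Li+].C[Cu-]C
Why: Silyl-assisted cuprate conjugate addition builds the C6 gem-dimethyl group and gives the C9a/C5a enol ether regiospecifically; MeLi releases the lithium enolate, which the allylic bromide alkylates. Attack should be axial on the half-chair enolate, anti to the pseudo-axial C6 methyl and to the C7 silyloxy group, which sets C5a (R) with the chain trans to the C7 oxygen; acid work-up removes the triethylsilyl group, and the minor cis isomer must be removed by chromatography here.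

Step 8
Reactants: 14 (2R,4S)-4-hydroxy-2-[(2Z)-3-iodobut-2-en-1-yl]-3,3-dimethylcyclohexan-1-one
Product: 15 (6R,8S)-6-[(2Z)-3-iodobut-2-en-1-yl]-7,7-dimethyl-1,4-dioxaspiro[4.5]decan-8-ol
Conditions: ethylene glycol, PPTS, benzene, reflux, Dean–Stark
Reagents that add atoms: ethylene glycol, OCCO
Why: Acid-catalysed ketalisation masks the C9a carbonyl so that C7 can be oxidised and reduced without touching it; the weak acid is chosen to keep enolisation toward C5a low.

Step 9
Reactants: 15 (6R,8S)-6-[(2Z)-3-iodobut-2-en-1-yl]-7,7-dimethyl-1,4-dioxaspiro[4.5]decan-8-ol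
Product: 16 (6R)-6-[(2Z)-3-iodobut-2-en-1-yl]-7,7-dimethyl-1,4-dioxaspiro[4.5]decan-8-one
Conditions: Dess–Martin periodinane, NaHCO3, CH2Cl2, rt
Reagents that add atoms: none
Why: Dess–Martin oxidation of the secondary alcohol under buffered conditions; C5a is now the only stereocentre and is not α to a carbonyl.

Step 10
Reactants: 16 (6R)-6-[(2Z)-3-iodobut-2-en-1-yl]-7,7-dimethyl-1,4-dioxaspiro[4.5]decan-8-one
Product: 18 (2R,4R)-4-hydroxy-2-[(2Z)-3-iodobut-2-en-1-yl]-3,3-dimethylcyclohexan-1-one, via cis hydroxy ketal 17 (not isolated)
Conditions: NaBH4, MeOH, −20 °C; then 1 M HCl, THF, rt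
Reagents that add atoms: water, O
Why: Hydride should add along the axial line of the C7 ketone, the face anti to the axial C6 methyl and syn to H5a (as in 4,4-dimethyl-3-keto terpenoids), giving the equatorial (7R) alcohol cis to the C5 chain; aqueous acid then hydrolyses the strained dioxolane.

Step 11
Reactants: 18 (2R,4R)-4-hydroxy-2-[(2Z)-3-iodobut-2-en-1-yl]-3,3-dimethylcyclohexan-1-one
Product: 19 (2R,4R)-4-[(tert-butyldimethylsilyl)oxy]-2-[(2Z)-3-iodobut-2-en-1-yl]-3,3-dimethylcyclohexan-1-one
Conditions: TBSOTf, 2,6-lutidine, CH2Cl2, −78 °C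
Reagents that add atoms: tert-butyldimethylsilyl trifluoromethanesulfonate, CC(C)(C)[Si](C)(C)OS(=O)(=O)C(F)(F)F
Why: Silylation of the hindered equatorial alcohol with the silyl triflate at low temperature, where 2,6-lutidine does not enolise the ketone.

Step 12
Reactants: 19 (2R,4R)-4-[(tert-butyldimethylsilyl)oxy]-2-[(2Z)-3-iodobut-2-en-1-yl]-3,3-dimethylcyclohexan-1-one; 20 (tert-butyldimethylsilyloxy)acetaldehyde
Product: 21 (2R,4R)-4-[(tert-butyldimethylsilyl)oxy]-2-[(2Z,4R)-5-[(tert-butyldimethylsilyl)oxy]-4-hydroxy-3-methylpent-2-en-1-yl]-3,3-dimethylcyclohexan-1-one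
Conditions: CrCl2 (3 equiv), chiral 2-(2-sulfonamidophenyl)oxazoline ligand (3.3 equiv), Et3N, NiCl2 (cat.), THF, rt
Reagents that add atoms: none
Why: Nozaki–Hiyama–Kishi coupling: zerovalent nickel inserts into the C–I bond with retention of the Z geometry, and transmetalation gives the alkenylchromium species, which adds to the aldehyde and not to the hindered ketone. The chiral ligand on chromium controls the aldehyde face (its enantiomer is chosen for Re-face attack, which gives (R) at C2); the ring stereocentres are too remote to interfere.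

Step 13
Reactants: 21 (2R,4R)-4-[(tert-butyldimethylsilyl)oxy]-2-[(2Z,4R)-5-[(tert-butyldimethylsilyl)oxy]-4-hydroxy-3-methylpent-2-en-1-yl]-3,3-dimethylcyclohexan-1-one
Product: 24 (2R,5aR,7R,9aS)-7-[(tert-butyldimethylsilyl)oxy]-2-{[(tert-butyldimethylsilyl)oxy]methyl}-3,6,6,9a-tetramethyl-2,5,5a,6,7,8,9,9a-octahydro-1-benzoxepine, via dimethylaluminium alkoxide 22 (not isolated), via oxocarbenium triflate 23 (not isolated)
Conditions: AlMe3 (4 equiv), CH2Cl2, −78 °C; then TMSOTf (2.5 equiv), −78 → −30 °C
Reagents that add atoms: trimethylaluminium, C[Al](C)C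
Why: Proposed new method: AlMe3 first turns the C2 hydroxyl into the dimethylaluminium alkoxide 22 (methane is lost) and removes traces of protic acid; TMSOTf then silylates the C9a carbonyl oxygen, the C2 oxygen adds to the activated carbonyl and the silyloxy group leaves, giving the ring B oxocarbenium ion 23, to which an aluminium-bound methyl adds irreversibly at C9a. The closest known reaction types are the reductive cyclisation of hydroxy ketones to oxepanes with Et3SiH and TMSOTf and the methylation of cyclic ketals with AlMe3; joining the two on an open hydroxy ketone is what is new. Ring B closes by attack of the hydroxyl oxygen on the carbonyl carbon (7-exo-trig), with the Z alkene holding O and C9a within reach. C9a is the only new stereocentre: in 23 ring A should keep the chair in which C5 and the C7 silyloxy group are equatorial, so the axial C6 methyl lies syn-axial to the axial line of attack on C9a, and methyl enters along the equatorial line, cis to H5a, giving (9aS) and the cis ring fusion. C2 keeps its configuration because its oxygen, not its carbon, takes part. The step needs cyclisation and methyl capture to outrun direct methyl addition of AlMe3 to the open ketone, proton loss from 23 to an enol ether and ionisation of the allylic C2–O bond; the hindered C9a carbonyl, the low temperature, the excess of methyl donor and the electron-withdrawing CH2OTBS group at C2 act in this sense.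

Step 14
Reactants: 24 (2R,5aR,7R,9aS)-7-[(tert-butyldimethylsilyl)oxy]-2-{[(tert-butyldimethylsilyl)oxy]methyl}-3,6,6,9a-tetramethyl-2,5,5a,6,7,8,9,9a-octahydro-1-benzoxepine
Product: 25 (2R,5aR,7R,9aS)-2-(hydroxymethyl)-3,6,6,9a-tetramethyl-2,5,5a,6,7,8,9,9a-octahydro-1-benzoxepin-7-ol
Conditions: TBAF, THF, 50 °C
Reagents that add atoms: none
Why: Fluoride cleaves both silyl ethers; the neopentyl-type secondary ether needs warming, and the ether and alkene are inert.

Step 15
Reactants: 25 (2R,5aR,7R,9aS)-2-(hydroxymethyl)-3,6,6,9a-tetramethyl-2,5,5a,6,7,8,9,9a-octahydro-1-benzoxepin-7-ol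
Product: 27 (2R,5aR,7S,9aS)-7-bromo-2-(bromomethyl)-3,6,6,9a-tetramethyl-2,5,5a,6,7,8,9,9a-octahydro-1-benzoxepine, via bromo alcohol 26 (not isolated)
Conditions: CBr4, PPh3, 2,6-lutidine, toluene, 0 → 70 °C
Reagents that add atoms: carbon tetrabromide, BrC(Br)(Br)Br
Why: Appel reaction: the primary alcohol is displaced first, then the oxyphosphonium of the equatorial C7 alcohol is displaced by bromide with inversion (SN2) to give the (7S) bromide; 2,6-lutidine keeps the medium non-acidic for the allylic ether.

## Compound list

1 | 3-methylcyclohex-2-en-1-one | CC1=CC(=O)CCC1 | starting material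
2 | 7-methyl-1,4-dioxaspiro[4.5]dec-7-ene | CC1=CCCC2(C1)OCCO2 | intermediate
3 | (1R,6S)-1-methylspiro[7-oxabicyclo[4.1.0]heptane-3,2'-[1,3]dioxolane] | C[C@]12O[C@H]1CCC1(C2)OCCO1 | intermediate
4 | (1R,6S)-1-methyl-7-oxabicyclo[4.1.0]heptan-3-one | C[C@]12O[C@H]1CCC(=O)C2 | intermediate
5 | (S)-4-hydroxy-3-methylcyclohex-2-en-1-one | O=C1C=C(C)[C@@H](O)CC1 | intermediate
6 | (S)-3-methyl-4-(triethylsilyloxy)cyclohex-2-en-1-one | O=C1C=C(C)[C@@H](O[Si](CC)(CC)CC)CC1 | intermediate
7 | but-2-yn-1-ol | CC#CCO | starting material
8 | sodium 2,2-bis(2-methoxyethoxy)-3-methyl-2,5-dihydro-1,2-oxaaluminol-2-uide (five-membered alkenylalanate, Al bound to O and to C3 of the butenyl unit) | CC1=CCO[Al-]1(OCCOC)OCCOC.[Na+] | intermediate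
9 | (Z)-3-iodobut-2-en-1-ol | C/C(I)=C/CO | intermediate
10 | (Z)-1-bromo-3-iodobut-2-ene | C/C(I)=C/CBr | intermediate
11 | {[(4S)-3,3-dimethyl-4-(triethylsilyloxy)cyclohex-1-en-1-yl]oxy}trimethylsilane | C[Si](C)(C)OC1=CC(C)(C)[C@@H](O[Si](CC)(CC)CC)CC1 | intermediate
12 | lithium (4S)-3,3-dimethyl-4-(triethylsilyloxy)cyclohex-1-en-1-olate | [Li+].[O-]C1=CC(C)(C)[C@@H](O[Si](CC)(CC)CC)CC1 | intermediate
13 | (2R,4S)-2-[(2Z)-3-iodobut-2-en-1-yl]-3,3-dimethyl-4-(triethylsilyloxy)cyclohexan-1-one | C/C(I)=C/C[C@@H]1C(C)(C)[C@@H](O[Si](CC)(CC)CC)CCC1=O | intermediate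
14 | (2R,4S)-4-hydroxy-2-[(2Z)-3-iodobut-2-en-1-yl]-3,3-dimethylcyclohexan-1-one | C/C(I)=C/C[C@@H]1C(C)(C)[C@@H](O)CCC1=O | intermediate
15 | (6R,8S)-6-[(2Z)-3-iodobut-2-en-1-yl]-7,7-dimethyl-1,4-dioxaspiro[4.5]decan-8-ol | C/C(I)=C/C[C@@H]1C(C)(C)[C@@H](O)CCC12OCCO2 | intermediate
16 | (6R)-6-[(2Z)-3-iodobut-2-en-1-yl]-7,7-dimethyl-1,4-dioxaspiro[4.5]decan-8-one | C/C(I)=C/C[C@@H]1C(C)(C)C(=O)CCC12OCCO2 | intermediate
17 | (6R,8R)-6-[(2Z)-3-iodobut-2-en-1-yl]-7,7-dimethyl-1,4-dioxaspiro[4.5]decan-8-ol | C/C(I)=C/C[C@@H]1C(C)(C)[C@H](O)CCC12OCCO2 | intermediate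
18 | (2R,4R)-4-hydroxy-2-[(2Z)-3-iodobut-2-en-1-yl]-3,3-dimethylcyclohexan-1-one | C/C(I)=C/C[C@@H]1C(C)(C)[C@H](O)CCC1=O | intermediate
19 | (2R,4R)-4-[(tert-butyldimethylsilyl)oxy]-2-[(2Z)-3-iodobut-2-en-1-yl]-3,3-dimethylcyclohexan-1-one | C/C(I)=C/C[C@@H]1C(C)(C)[C@H](O[Si](C)(C)C(C)(C)C)CCC1=O | intermediate
20 | (tert-butyldimethylsilyloxy)acetaldehyde | O=CCO[Si](C)(C)C(C)(C)C | starting material
21 | (2R,4R)-4-[(tert-butyldimethylsilyl)oxy]-2-[(2Z,4R)-5-[(tert-butyldimethylsilyl)oxy]-4-hydroxy-3-methylpent-2-en-1-yl]-3,3-dimethylcyclohexan-1-one | C/C(=C/C[C@@H]1C(C)(C)[C@H](O[Si](C)(C)C(C)(C)C)CCC1=O)[C@@H](O)CO[Si](C)(C)C(C)(C)C | intermediate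
22 | O-dimethylaluminium alkoxide of 21 (AlMe2 on the C2 oxygen) | C/C(=C/C[C@@H]1C(C)(C)[C@H](O[Si](C)(C)C(C)(C)C)CCC1=O)[C@@H](O[Al](C)C)CO[Si](C)(C)C(C)(C)C | intermediate
23 | (2R,5aR,7R)-7-[(tert-butyldimethylsilyl)oxy]-2-{[(tert-butyldimethylsilyl)oxy]methyl}-3,6,6-trimethyl-5,5a,6,7,8,9-hexahydro-2H-1-benzoxepin-1-ium trifluoromethanesulfonate (O1=C9a oxocarbenium ion) | CC1=CC[C@@H]2C(C)(C)[C@H](O[Si](C)(C)C(C)(C)C)CCC2=[O+][C@H]1CO[Si](C)(C)C(C)(C)C.[O-]S(=O)(=O)C(F)(F)F | intermediate
24 | (2R,5aR,7R,9aS)-7-[(tert-butyldimethylsilyl)oxy]-2-{[(tert-butyldimethylsilyl)oxy]methyl}-3,6,6,9a-tetramethyl-2,5,5a,6,7,8,9,9a-octahydro-1-benzoxepine | CC1=CC[C@@H]2C(C)(C)[C@H](O[Si](C)(C)C(C)(C)C)CC[C@]2(C)O[C@H]1CO[Si](C)(C)C(C)(C)C | intermediate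
25 | (2R,5aR,7R,9aS)-2-(hydroxymethyl)-3,6,6,9a-tetramethyl-2,5,5a,6,7,8,9,9a-octahydro-1-benzoxepin-7-ol | CC1=CC[C@@H]2C(C)(C)[C@H](O)CC[C@]2(C)O[C@H]1CO | intermediate
26 | (2R,5aR,7R,9aS)-2-(bromomethyl)-3,6,6,9a-tetramethyl-2,5,5a,6,7,8,9,9a-octahydro-1-benzoxepin-7-ol | CC1=CC[C@@H]2C(C)(C)[C@H](O)CC[C@]2(C)O[C@H]1CBr | intermediate
27 | (2R,5aR,7S,9aS)-7-bromo-2-(bromomethyl)-3,6,6,9a-tetramethyl-2,5,5a,6,7,8,9,9a-octahydro-1-benzoxepine | CC1=CC[C@@H]2C(C)(C)[C@@H](Br)CC[C@]2(C)O[C@H]1CBr | target

## Step count and least certain steps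

Total step count: 15 (steps 5 and 6 make bromide 10 in a side branch). Longest linear sequence: 13 steps (1–4, then 7–15).

**Step 13 (key step, proposed new method).**
- What may go wrong: direct methyl transfer from AlMe3 to the open ketone before ring closure; proton loss from the oxocarbenium ion to a cyclic enol ether, which also scrambles C5a; ionisation of the allylic C2–O bond with allylic transposition; and poor facial selectivity at C9a, because the C2 side chain lies on the face from which methyl must enter.
- Fallback (known reaction types: bridged ketal formation from a keto diol, and retentive ring opening of such ketals by AlMe3): it sets out from 21. Selective cleavage of the primary silyl ether (HF·pyridine, pyridine, THF, 0 °C) gives the keto diol F1. Under PPTS in CH2Cl2 over molecular sieves this closes to the bridged ketal F2, in which C9a carries O1 and the oxygen of the CH2O arm. The five-membered ketal ring can only form with that second oxygen on the face of the CH2 group, which is where the methyl has to go. AlMe3 (toluene, 0 °C → rt) should coordinate the less hindered primary oxygen, break its bond to C9a and hand methyl to the same face, giving the alcohol F3. TBAF then returns to the route at 25.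

**Step 7 (conjugate addition and alkylation).**
- What may go wrong: slow C-alkylation at the enolate carbon next to the quaternary centre, with proton exchange, and incomplete or reversed facial control. Because C7 is oxidised in step 9, any cis isomer carried forward would erode enantiopurity.
- Fallback: it sets out from 2 and returns at 19. If the alkylation favours the cis isomer, the relay of steps 8–11 is dropped and the enantiomeric enone is used. Epoxidation of 2 with the D-fructose-derived Shi ketone gives the epoxy ketal F4, hydrolysis gives the (R)-hydroxy enone F5, and TBSCl gives the silyl ether F6. Conjugate methylation to the trimethylsilyl enol ether F7, release of the lithium enolate F8 and alkylation with 10 would then give 19 directly, four steps shorter.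

**Step 12 (asymmetric alkenylchromium addition).**
- What may go wrong: insufficient reagent control at C2 with a trisubstituted, α-branched alkenyl iodide, and slow coupling.
- Fallback: it sets out from 19 and returns at 21. Coupling without chiral ligand (CrCl2, NiCl2 cat., DMSO) gives the mixture of C2 epimers F9. MnO2 oxidises only the allylic alcohol to the enone F10. Corey–Bakshi–Shibata reduction with the (R)-oxazaborolidine and catecholborane at −78 °C should reduce the enone carbonyl much faster than the hindered ring ketone and set C2 (R).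

**Step 15 (substitution at C7).**
- What may go wrong: elimination toward C8 or a 1,2-methyl shift from C6 instead of SN2 displacement, because the carbinol is neopentyl-type and the nucleophile must approach past the axial hydrogens.
- Fallback: it sets out from 25 and returns at 27. The Appel reaction is stopped at 0 °C at the bromo alcohol 26. ClCH2SO2Cl and pyridine give the chloromethanesulfonate F11, and LiBr in DMF at 50–60 °C displaces this better, non-acidic leaving group with inversion.

## Further compounds

F1 | step 13 | (2R,4R)-4-[(tert-butyldimethylsilyl)oxy]-2-[(2Z,4R)-4,5-dihydroxy-3-methylpent-2-en-1-yl]-3,3-dimethylcyclohexan-1-one | C/C(=C/C[C@@H]1C(C)(C)[C@H](O[Si](C)(C)C(C)(C)C)CCC1=O)[C@@H](O)CO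
F2 | step 13 | bridged ketal of F1 (C9a bonded to O1 and to the oxygen of the C2 CH2O arm; C7 silyl ether kept) | CC1=CC[C@@H]2C(C)(C)[C@H](O[Si](C)(C)C(C)(C)C)CC[C@@]23OC[C@@H]1O3
F3 | step 13 | [(2R,5aR,7R,9aS)-7-[(tert-butyldimethylsilyl)oxy]-3,6,6,9a-tetramethyl-2,5,5a,6,7,8,9,9a-octahydro-1-benzoxepin-2-yl]methanol | CC1=CC[C@@H]2C(C)(C)[C@H](O[Si](C)(C)C(C)(C)C)CC[C@]2(C)O[C@H]1CO
F4 | step 7 | (1S,6R)-1-methylspiro[7-oxabicyclo[4.1.0]heptane-3,2'-[1,3]dioxolane] | C[C@@]12O[C@@H]1CCC1(C2)OCCO1
F5 | step 7 | (R)-4-hydroxy-3-methylcyclohex-2-en-1-one | O=C1C=C(C)[C@H](O)CC1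
F6 | step 7 | (R)-4-[(tert-butyldimethylsilyl)oxy]-3-methylcyclohex-2-en-1-one | O=C1C=C(C)[C@H](O[Si](C)(C)C(C)(C)C)CC1
F7 | step 7 | {[(4R)-4-[(tert-butyldimethylsilyl)oxy]-3,3-dimethylcyclohex-1-en-1-yl]oxy}trimethylsilane | C[Si](C)(C)OC1=CC(C)(C)[C@H](O[Si](C)(C)C(C)(C)C)CC1
F8 | step 7 | lithium (4R)-4-[(tert-butyldimethylsilyl)oxy]-3,3-dimethylcyclohex-1-en-1-olate | [Li+].[O-]C1=CC(C)(C)[C@H](O[Si](C)(C)C(C)(C)C)CC1
F9 | step 12 | (2R,4R)-4-[(tert-butyldimethylsilyl)oxy]-2-[(2Z)-5-[(tert-butyldimethylsilyl)oxy]-4-hydroxy-3-methylpent-2-en-1-yl]-3,3-dimethylcyclohexan-1-one, both epimers at the side-chain carbinol | C/C(=C/C[C@@H]1C(C)(C)[C@H](O[Si](C)(C)C(C)(C)C)CCC1=O)C(O)CO[Si](C)(C)C(C)(C)C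
F10 | step 12 | (2R,4R)-4-[(tert-butyldimethylsilyl)oxy]-2-[(2Z)-5-[(tert-butyldimethylsilyl)oxy]-3-methyl-4-oxopent-2-en-1-yl]-3,3-dimethylcyclohexan-1-one | C/C(=C/C[C@@H]1C(C)(C)[C@H](O[Si](C)(C)C(C)(C)C)CCC1=O)C(=O)CO[Si](C)(C)C(C)(C)C
F11 | step 15 | (2R,5aR,7R,9aS)-2-(bromomethyl)-3,6,6,9a-tetramethyl-2,5,5a,6,7,8,9,9a-octahydro-1-benzoxepin-7-yl chloromethanesulfonate | CC1=CC[C@@H]2C(C)(C)[C@H](OS(=O)(=O)CCl)CC[C@]2(C)O[C@H]1CBr
A1 | alternative 1 | (4aR,6R,8aS)-6-hydroxy-2,5,5,8a-tetramethyl-4a,5,6,7,8,8a-hexahydronaphthalen-1(4H)-one | CC1=CC[C@@H]2C(C)(C)[C@H](O)CC[C@]2(C)C1=O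
A2 | alternative 2 | (5aR,7R,9aS)-7-[(tert-butyldimethylsilyl)oxy]-3,6,6,9a-tetramethyl-5a,6,7,8,9,9a-hexahydro-1-benzoxepin-2(5H)-one | CC1=CC[C@@H]2C(C)(C)[C@H](O[Si](C)(C)C(C)(C)C)CC[C@]2(C)OC1=O
A3 | alternative 3 | (2R,5aR,7R,9aS)-2-(bromomethyl)-7-[(tert-butyldimethylsilyl)oxy]-3,6,6,9a-tetramethyl-2,5,5a,6,7,8,9,9a-octahydro-1-benzoxepine | CC1=CC[C@@H]2C(C)(C)[C@H](O[Si](C)(C)C(C)(C)C)CC[C@]2(C)O[C@H]1CBr
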